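Everything rests on disconnecting the C4–C4a bond of the 2H-chromene. A gold-catalysed 6-endo-dig hydroarylation lets C4a, the only free carbon ortho to O1 (C8 carries the methyl group), attack the terminal alkyne carbon of an aryl tertiary propargyl ether. One operation closes the pyran ring and creates the cis C3=C4 alkene, while the C2–O1 bond, and with it the (S) centre derived from geraniol, is never broken. The precursor is the bis-silylated (4S)-4-aryloxy-4-methylhex-5-yn-1-ol 14, its side chain already shortened to three carbons. A nickel-catalysed decarboxylative alkenylation later joins the chromene acid to a separately built (R)-iodoalkenyl butenolide.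

Key step: step 9

Remark: alkoxides, acetylides and enolates made by deprotonating a numbered compound immediately before it reacts are treated as the reactive form of that compound and are not numbered separately.

Step 1
Reactants: 1 geraniol
Product: 2 [(2S,3S)-3-methyl-3-(4-methylpent-3-en-1-yl)oxiran-2-yl]methanol
Conditions: Ti(OiPr)4 (cat.), L-(+)-diethyl tartrate (cat.), t-BuOOH, 4 Å molecular sieves, CH2Cl2, −20 °C
Reagents that add atoms: tert-butyl hydroperoxide, CC(C)(C)OO
Why: Katsuki–Sharpless asymmetric epoxidation of the allylic alcohol, in which the titanium–L-(+)-tartrate catalyst delivers oxygen to one face of the E alkene and so should set both epoxide centres as (2S,3S) in high enantiomeric excess, C3 being the carbon that ends as C2 of the chromene.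

Step 2
Reactants: 2 [(2S,3S)-3-methyl-3-(4-methylpent-3-en-1-yl)oxiran-2-yl]methanol
Product: 3 (2S,3R)-3-(chloromethyl)-2-methyl-2-(4-methylpent-3-en-1-yl)oxirane
Conditions: PPh3, CCl4, NaHCO3, reflux
Reagents that add atoms: tetrachloromethane, ClC(Cl)(Cl)Cl
Why: Appel reaction, in which the alkoxyphosphonium ion is displaced by chloride at the primary carbon (SN2) in a bicarbonate-buffered neutral medium that leaves the epoxide and both stereocentres untouched.

Step 3
Reactants: 3 (2S,3R)-3-(chloromethyl)-2-methyl-2-(4-methylpent-3-en-1-yl)oxirane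
Product: 5 (3S)-3,7-dimethyloct-6-en-1-yn-3-ol, via lithium chloroallylic alkoxide 4 (not isolated)
Conditions: n-BuLi (3.3 equiv), THF, −40 → 0 °C; aq NH4Cl
Reagents that add atoms: none
Why: Base-induced fragmentation of a 2,3-epoxy chloride, in which lithiation next to chlorine triggers a β-elimination that opens the epoxide to alkoxide 4, a second dehydrochlorination gives the alkyne and the third equivalent holds it as the acetylide, so the C–O bond of the tertiary centre is never broken and its (S) configuration is kept.

Step 4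
Reactants: 5 (3S)-3,7-dimethyloct-6-en-1-yn-3-ol; 6 4-fluoro-3-methylbenzonitrile
Product: 7 4-{[(3S)-3,7-dimethyloct-6-en-1-yn-3-yl]oxy}-3-methylbenzonitrile
Conditions: KN(SiMe3)2 (1.05 equiv), THF, 0 °C; then 6, DMF, 0 °C → rt
Reagents that add atoms: none
Why: Nucleophilic aromatic substitution (addition–elimination through a Meisenheimer adduct) of the tertiary potassium alkoxide at the fluorine-bearing carbon para to the nitrile, an activating group that, unlike an aldehyde, cannot be attacked by alkoxide or traces of acetylide, and since only the O–aryl bond is formed the carbinol centre keeps its configuration.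

Step 5
Reactants: 7 4-{[(3S)-3,7-dimethyloct-6-en-1-yn-3-yl]oxy}-3-methylbenzonitrile
Product: 9 4-{[(3S)-6-hydroxy-3-methylhex-1-yn-3-yl]oxy}-3-methylbenzonitrile, via aldehyde 8 (not isolated)
Conditions: O3, CH2Cl2/MeOH, −78 °C (Sudan Red 7B end-point); then NaBH4, −78 °C → rt
Reagents that add atoms: ozone, [O-][O+]=O
Why: Ozonolysis with reductive work-up, in which the electron-rich trisubstituted alkene should react with ozone far faster than the terminal alkyne or the nitrile-deactivated arene, and NaBH4 reduces aldehyde 8 without touching the nitrile.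

Step 6
Reactants: 9 4-{[(3S)-6-hydroxy-3-methylhex-1-yn-3-yl]oxy}-3-methylbenzonitrile
Product: 11 4-{[(3S)-6-hydroxy-3-methylhex-1-yn-3-yl]oxy}-3-methylbenzaldehyde, via N-aluminated aldimine 10 (not isolated)
Conditions: i-Bu2AlH (2.5 equiv), toluene, −78 → −20 °C; then aq potassium sodium tartrate, dilute citric acid, rt
Reagents that add atoms: water, O
Why: Partial reduction of the nitrile with i-Bu2AlH should stop at aldimine 10 at low temperature (the first equivalent being consumed by the hydroxyl group), and aqueous work-up hydrolyses it to the aldehyde without involving the stereocentre.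

Step 7
Reactants: 11 4-{[(3S)-6-hydroxy-3-methylhex-1-yn-3-yl]oxy}-3-methylbenzaldehyde
Product: 13 4-{[(3S)-6-hydroxy-3-methylhex-1-yn-3-yl]oxy}-3-methylphenol, via aryl formate 12 (not isolated)
Conditions: mCPBA, NaHCO3, CH2Cl2, 0 °C → rt; aq Na2S2O3; then K2CO3 (cat.), MeOH, 0 °C
Reagents that add atoms: 3-chloroperoxybenzoic acid, OOC(=O)c1cccc(Cl)c1
Why: Baeyer–Villiger (Dakin-type) oxidation in which the electron-rich 4-alkoxy-3-methylphenyl group migrates in the Criegee adduct to give formate 12, which mild methanolysis cleaves to the phenol, while the alkyne and the alcohol are inert to the peracid at this temperature.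

Step 8
Reactants: 13 4-{[(3S)-6-hydroxy-3-methylhex-1-yn-3-yl]oxy}-3-methylphenol
Product: 14 tert-butyl({(4S)-4-[4-(tert-butyldimethylsilyloxy)-2-methylphenoxy]-4-methylhex-5-yn-1-yl}oxy)dimethylsilane
Conditions: t-BuMe2SiCl (2.5 equiv), imidazole, DMF, rt
Reagents that add atoms: tert-butyldimethylsilyl chloride, CC(C)(C)[Si](C)(C)Cl
Why: Imidazole-promoted silylation converts the phenol and the primary alcohol into silyl ethers in one operation, so that no O–H group can add to the gold-activated alkyne in step 9 and the two oxygens can later be told apart by their different acid lability.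

Step 9
Reactants: 14 tert-butyl({(4S)-4-[4-(tert-butyldimethylsilyloxy)-2-methylphenoxy]-4-methylhex-5-yn-1-yl}oxy)dimethylsilane
Product: 15 (2S)-6-(tert-butyldimethylsilyloxy)-2-[3-(tert-butyldimethylsilyloxy)propyl]-2,8-dimethyl-2H-chromene
Conditions: Ph3PAuNTf2 (2 mol %), 4 Å molecular sieves, CH2Cl2, rt
Reagents that add atoms: none
Why: Ph3PAuNTf2 (cationic monovalent gold) binds the terminal alkyne of 14, and the arene attacks the terminal alkyne carbon anti to gold through its free carbon ortho to the ether oxygen (the future C4a), giving a Wheland-type vinylgold intermediate that rearomatises and is protodeaurated to the cis C3=C4 alkene. The closest known reaction type is the gold-catalysed intramolecular hydroarylation of aryl propargyl ethers, 1,1-disubstituted ones included, to 2H-chromenes. The pyran ring closes in the 6-endo-dig mode and the new bond is C4–C4a. No stereocentre is created, and because no bond to the quaternary carbon is broken (the C2–O1 bond stays intact, unlike in a thermal propargyl Claisen sequence), the (S) configuration fixed in step 1 should be carried into C2. The step needs 6-endo over 5-exo closure, a single site of attack and no ionisation of the tertiary ether: the terminal alkyne and the ortho-directing ether oxygen favour attack at the terminal carbon, the second ortho position is blocked by the methyl group (C8), and the neutral room-temperature conditions with both oxygens silylated and the prenyl alkene already removed leave gold no competing nucleophile or enyne pathway.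

Step 10
Reactants: 15 (2S)-6-(tert-butyldimethylsilyloxy)-2-[3-(tert-butyldimethylsilyloxy)propyl]-2,8-dimethyl-2H-chromene
Product: 16 3-[(2S)-6-(tert-butyldimethylsilyloxy)-2,8-dimethyl-2H-chromen-2-yl]propan-1-ol
Conditions: 10-camphorsulfonic acid (10 mol %), MeOH/CH2Cl2, 0 °C; Et3N quench
Reagents that add atoms: none
Why: Acid-catalysed methanolysis (selective desilylation) should remove the primary alkyl silyl ether much faster than the aryl silyl ether, whose oxygen is less basic, under conditions mild enough for the 2H-chromene.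

Step 11
Reactants: 16 3-[(2S)-6-(tert-butyldimethylsilyloxy)-2,8-dimethyl-2H-chromen-2-yl]propan-1-ol
Product: 18 3-[(2S)-6-(tert-butyldimethylsilyloxy)-2,8-dimethyl-2H-chromen-2-yl]propanoic acid, via aldehyde 17 (not isolated)
Conditions: TEMPO (20 mol %), PhI(OAc)2 (2.2 equiv), MeCN/H2O, rt
Reagents that add atoms: water, O
Why: TEMPO-catalysed oxidation with PhI(OAc)2 as terminal oxidant takes the primary alcohol to aldehyde 17 and, through its hydrate in the aqueous medium, on to the acid, without affecting the aryl silyl ether or the chromene alkene.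

Step 12
Reactants: 18 3-[(2S)-6-(tert-butyldimethylsilyloxy)-2,8-dimethyl-2H-chromen-2-yl]propanoic acid
Product: 19 1,3-dioxoisoindolin-2-yl 3-[(2S)-6-(tert-butyldimethylsilyloxy)-2,8-dimethyl-2H-chromen-2-yl]propanoate
Conditions: N-hydroxyphthalimide, i-PrN=C=N-i-Pr, DMAP (cat.), CH2Cl2, rt
Reagents that add atoms: N-hydroxyphthalimide, ON1C(=O)c2ccccc2C1=O
Why: Steglich-type carbodiimide coupling of the acid with N-hydroxyphthalimide gives the redox-active ester under neutral conditions.

Step 13
Reactants: 20 (2R)-2-(chloromethyl)oxirane; 21 ethynyltrimethylsilane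
Product: 22 (2R)-1-chloro-5-(trimethylsilyl)pent-4-yn-2-ol
Conditions: 21, n-BuLi, THF, −78 °C; BF3·OEt2; then 20, −78 °C
Reagents that add atoms: none
Why: Yamaguchi–Hirao alkynylation, a BF3-activated SN2 opening of the epoxide at its unsubstituted carbon by the lithium acetylide at −78 °C, where chloride displacement and epoxide re-closure should not compete, so the stereocentre of 20 is carried over unchanged.

Step 14
Reactants: 22 (2R)-1-chloro-5-(trimethylsilyl)pent-4-yn-2-ol
Product: 23 (2R)-1-chloropent-4-yn-2-ol
Conditions: Bu4NF, AcOH, THF, 0 °C → rt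
Reagents that add atoms: none
Why: Fluoride-induced protodesilylation of the alkynylsilane, buffered with acetic acid so that the chlorohydrin does not close to a volatile epoxide.

Step 15
Reactants: 23 (2R)-1-chloropent-4-yn-2-ol
Product: 25 (2R,4E)-1-chloro-5-iodo-4-methylpent-4-en-2-ol, via alkenylalane 24 (not isolated)
Conditions: Me3Al (3 equiv), Cp2ZrCl2 (25 mol %), CH2Cl2, 0 °C → rt; then I2, THF, −30 → 0 °C
Reagents that add atoms: trimethylaluminium, C[Al](C)C; iodine, II
Why: Negishi zirconium-catalysed carboalumination, in which syn addition of methyl and aluminium across the terminal alkyne with methyl on the internal carbon gives alkenylalane 24, whose iodinolysis with retention should furnish the E iodoalkene, the hydroxyl group being carried as its aluminium alkoxide and the carbinol centre left untouched.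

Step 16
Reactants: 25 (2R,4E)-1-chloro-5-iodo-4-methylpent-4-en-2-ol
Product: 26 (2R)-2-[(2E)-3-iodo-2-methylprop-2-en-1-yl]oxirane
Conditions: K2CO3, MeOH, rt
Reagents that add atoms: none
Why: Intramolecular Williamson etherification (3-exo-tet displacement of chloride by the alkoxide) forms the epoxide, and the stereocentre, being the carbon that bears the attacking oxygen, is retained.

Step 17
Reactants: 26 (2R)-2-[(2E)-3-iodo-2-methylprop-2-en-1-yl]oxirane; 27 (phenylsulfanyl)acetic acid
Product: 29 (5R)-5-[(2E)-3-iodo-2-methylprop-2-en-1-yl]-3-(phenylsulfanyl)oxolan-2-one, via hydroxy acid 28 (not isolated)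
Conditions: 27, LiN(i-Pr)2 (2.1 equiv), THF, −78 → 0 °C; then 26, 0 °C → rt; aq HCl; TsOH·H2O (cat.), toluene, 60 °C
Reagents that add atoms: none
Why: The dianion of (phenylsulfanyl)acetic acid opens the terminal epoxide at its CH2 carbon (SN2) and the resulting γ-hydroxy acid 28 lactonises under acid catalysis, so C5 of the lactone keeps the configuration of 26 because its C–O bond is never broken.

Step 18
Reactants: 29 (5R)-5-[(2E)-3-iodo-2-methylprop-2-en-1-yl]-3-(phenylsulfanyl)oxolan-2-one; 30 5-bromo-2-methylpent-2-ene
Product: 31 (5R)-5-[(2E)-3-iodo-2-methylprop-2-en-1-yl]-3-(4-methylpent-3-en-1-yl)-3-(phenylsulfanyl)oxolan-2-one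
Conditions: LiN(i-Pr)2, THF, −78 °C; then 30, DMPU, −78 °C → rt
Reagents that add atoms: none
Why: Alkylation (SN2) of the sulfur-stabilised lactone enolate with the primary homoallylic bromide, the soft and weakly basic enolate favouring substitution over elimination, and the new quaternary C3 may form as a mixture of epimers because this centre becomes sp2 in step 19.

Step 19
Reactants: 31 (5R)-5-[(2E)-3-iodo-2-methylprop-2-en-1-yl]-3-(4-methylpent-3-en-1-yl)-3-(phenylsulfanyl)oxolan-2-one
Product: 33 (5R)-5-[(2E)-3-iodo-2-methylprop-2-en-1-yl]-3-(4-methylpent-3-en-1-yl)furan-2(5H)-one, via sulfoxide 32 (not isolated)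
Conditions: NaIO4, MeOH/H2O, 0 °C → rt; then CaCO3, toluene, 100 °C
Reagents that add atoms: none
Why: Periodate oxidation of the sulfide to the sulfoxide, which spares the alkenes and the alkenyl iodide, followed by thermal syn-elimination (sulfoxide pyrolysis) of benzenesulfenic acid towards the ring CH2, should give the conjugated endocyclic butenolide under neutral conditions that cannot epimerise C5.

Step 20
Reactants: 19 1,3-dioxoisoindolin-2-yl 3-[(2S)-6-(tert-butyldimethylsilyloxy)-2,8-dimethyl-2H-chromen-2-yl]propanoate; 33 (5R)-5-[(2E)-3-iodo-2-methylprop-2-en-1-yl]-3-(4-methylpent-3-en-1-yl)furan-2(5H)-one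
Product: 34 (5R)-5-{(2E)-5-[(2S)-6-(tert-butyldimethylsilyloxy)-2,8-dimethyl-2H-chromen-2-yl]-2-methylpent-2-en-1-yl}-3-(4-methylpent-3-en-1-yl)furan-2(5H)-one
Conditions: NiBr2·(MeOCH2CH2OMe) (20 mol %), 4,4'-di-tert-butyl-2,2'-bipyridine, Zn dust, DMA, rt
Reagents that add atoms: none
Why: Nickel-catalysed reductive decarboxylative alkenylation (cross-electrophile coupling of a redox-active ester with an alkenyl iodide), in which zinc turns over low-valent nickel that adds oxidatively to the C–I bond and reduces 19 to a primary alkyl radical with loss of CO2 and phthalimide, and radical capture followed by reductive elimination should form the C(sp3)–C(sp2) bond with retention of the E geometry while the non-basic medium leaves both stereocentres alone.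

Step 21
Reactants: 34 (5R)-5-{(2E)-5-[(2S)-6-(tert-butyldimethylsilyloxy)-2,8-dimethyl-2H-chromen-2-yl]-2-methylpent-2-en-1-yl}-3-(4-methylpent-3-en-1-yl)furan-2(5H)-one
Product: 35 tuberatolide B
Conditions: Bu4NF, AcOH, THF, 0 °C
Reagents that add atoms: none
Why: Fluoride cleaves the aryl silyl ether (strong Si–F bond, good phenoxide leaving group), and the acetic acid buffer keeps the medium from becoming basic enough to epimerise C5 or open the butenolide.

Compound list
1 | geraniol, (2E)-3,7-dimethylocta-2,6-dien-1-ol | CC(C)=CCC/C(C)=C/CO | starting material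
2 | [(2S,3S)-3-methyl-3-(4-methylpent-3-en-1-yl)oxiran-2-yl]methanol | CC(C)=CCC[C@]1(C)O[C@H]1CO | intermediate
3 | (2S,3R)-3-(chloromethyl)-2-methyl-2-(4-methylpent-3-en-1-yl)oxirane | CC(C)=CCC[C@]1(C)O[C@H]1CCl | intermediate
4 | lithium (3S)-1-chloro-3,7-dimethylocta-1,6-dien-3-olate (geometry of the chloroalkene not defined) | CC(C)=CCC[C@@]([O-])(C)C=CCl.[Li+] | intermediate
5 | (3S)-3,7-dimethyloct-6-en-1-yn-3-ol | CC(C)=CCC[C@@](O)(C)C#C | intermediate
6 | 4-fluoro-3-methylbenzonitrile | Cc1cc(C#N)ccc1F | starting material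
7 | 4-{[(3S)-3,7-dimethyloct-6-en-1-yn-3-yl]oxy}-3-methylbenzonitrile | CC(C)=CCC[C@@](Oc1ccc(C#N)cc1C)(C)C#C | intermediate
8 | 3-methyl-4-{[(3S)-3-methyl-6-oxohex-1-yn-3-yl]oxy}benzonitrile | O=CCC[C@@](Oc1ccc(C#N)cc1C)(C)C#C | intermediate
9 | 4-{[(3S)-6-hydroxy-3-methylhex-1-yn-3-yl]oxy}-3-methylbenzonitrile | OCCC[C@@](Oc1ccc(C#N)cc1C)(C)C#C | intermediate
10 | (4S)-4-[4-(iminomethyl)-2-methylphenoxy]-4-methylhex-5-yn-1-ol (present as its aluminium derivative) | OCCC[C@@](Oc1ccc(C=N)cc1C)(C)C#C | intermediate
11 | 4-{[(3S)-6-hydroxy-3-methylhex-1-yn-3-yl]oxy}-3-methylbenzaldehyde | OCCC[C@@](Oc1ccc(C=O)cc1C)(C)C#C | intermediate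
12 | 4-{[(3S)-6-hydroxy-3-methylhex-1-yn-3-yl]oxy}-3-methylphenyl formate | OCCC[C@@](Oc1ccc(OC=O)cc1C)(C)C#C | intermediate
13 | 4-{[(3S)-6-hydroxy-3-methylhex-1-yn-3-yl]oxy}-3-methylphenol | OCCC[C@@](Oc1ccc(O)cc1C)(C)C#C | intermediate
14 | tert-butyl({(4S)-4-[4-(tert-butyldimethylsilyloxy)-2-methylphenoxy]-4-methylhex-5-yn-1-yl}oxy)dimethylsilane | CC(C)(C)[Si](C)(C)OCCC[C@@](Oc1ccc(O[Si](C)(C)C(C)(C)C)cc1C)(C)C#C | intermediate
15 | (2S)-6-(tert-butyldimethylsilyloxy)-2-[3-(tert-butyldimethylsilyloxy)propyl]-2,8-dimethyl-2H-chromene | CC(C)(C)[Si](C)(C)OCCC[C@@]1(C)C=Cc2cc(O[Si](C)(C)C(C)(C)C)cc(C)c2O1 | intermediate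
16 | 3-[(2S)-6-(tert-butyldimethylsilyloxy)-2,8-dimethyl-2H-chromen-2-yl]propan-1-ol | OCCC[C@@]1(C)C=Cc2cc(O[Si](C)(C)C(C)(C)C)cc(C)c2O1 | intermediate
17 | 3-[(2S)-6-(tert-butyldimethylsilyloxy)-2,8-dimethyl-2H-chromen-2-yl]propanal | O=CCC[C@@]1(C)C=Cc2cc(O[Si](C)(C)C(C)(C)C)cc(C)c2O1 | intermediate
18 | 3-[(2S)-6-(tert-butyldimethylsilyloxy)-2,8-dimethyl-2H-chromen-2-yl]propanoic acid | OC(=O)CC[C@@]1(C)C=Cc2cc(O[Si](C)(C)C(C)(C)C)cc(C)c2O1 | intermediate
19 | 1,3-dioxoisoindolin-2-yl 3-[(2S)-6-(tert-butyldimethylsilyloxy)-2,8-dimethyl-2H-chromen-2-yl]propanoate | O=C(CC[C@@]1(C)C=Cc2cc(O[Si](C)(C)C(C)(C)C)cc(C)c2O1)ON1C(=O)c2ccccc2C1=O | intermediate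
20 | (2R)-2-(chloromethyl)oxirane, (R)-epichlorohydrin | ClC[C@H]1CO1 | starting material
21 | ethynyltrimethylsilane | C#C[Si](C)(C)C | starting material
22 | (2R)-1-chloro-5-(trimethylsilyl)pent-4-yn-2-ol | ClC[C@H](O)CC#C[Si](C)(C)C | intermediate
23 | (2R)-1-chloropent-4-yn-2-ol | ClC[C@H](O)CC#C | intermediate
24 | dimethylaluminium alkoxide of (2R,4E)-1-chloro-5-(dimethylalumanyl)-4-methylpent-4-en-2-ol | ClC[C@H](O[Al](C)C)C/C(C)=C/[Al](C)C | intermediate
25 | (2R,4E)-1-chloro-5-iodo-4-methylpent-4-en-2-ol | ClC[C@H](O)C/C(C)=C/I | intermediate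
26 | (2R)-2-[(2E)-3-iodo-2-methylprop-2-en-1-yl]oxirane | C1[C@H](O1)C/C(C)=C/I | intermediate
27 | (phenylsulfanyl)acetic acid | OC(=O)CSc1ccccc1 | starting material
28 | (4R,6E)-4-hydroxy-7-iodo-6-methyl-2-(phenylsulfanyl)hept-6-enoic acid (both C2 epimers) | OC(=O)C(Sc1ccccc1)C[C@H](O)C/C(C)=C/I | intermediate
29 | (5R)-5-[(2E)-3-iodo-2-methylprop-2-en-1-yl]-3-(phenylsulfanyl)oxolan-2-one (both C3 epimers) | O=C1O[C@H](C/C(C)=C/I)CC1Sc1ccccc1 | intermediate
30 | 5-bromo-2-methylpent-2-ene | CC(C)=CCCBr | starting material
31 | (5R)-5-[(2E)-3-iodo-2-methylprop-2-en-1-yl]-3-(4-methylpent-3-en-1-yl)-3-(phenylsulfanyl)oxolan-2-one (both C3 epimers) | O=C1O[C@H](C/C(C)=C/I)CC1(CCC=C(C)C)Sc1ccccc1 | intermediate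
32 | (5R)-3-(benzenesulfinyl)-5-[(2E)-3-iodo-2-methylprop-2-en-1-yl]-3-(4-methylpent-3-en-1-yl)oxolan-2-one | O=C1O[C@H](C/C(C)=C/I)CC1(CCC=C(C)C)S(=O)c1ccccc1 | intermediate
33 | (5R)-5-[(2E)-3-iodo-2-methylprop-2-en-1-yl]-3-(4-methylpent-3-en-1-yl)furan-2(5H)-one | CC(C)=CCCC1=C[C@@H](C/C(C)=C/I)OC1=O | intermediate
34 | (5R)-5-{(2E)-5-[(2S)-6-(tert-butyldimethylsilyloxy)-2,8-dimethyl-2H-chromen-2-yl]-2-methylpent-2-en-1-yl}-3-(4-methylpent-3-en-1-yl)furan-2(5H)-one | CC(C)=CCCC1=C[C@@H](C/C(C)=C/CC[C@@]2(C)C=Cc3cc(O[Si](C)(C)C(C)(C)C)cc(C)c3O2)OC1=O | intermediate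
35 | tuberatolide B, (5R)-5-{(2E)-5-[(2S)-6-hydroxy-2,8-dimethyl-2H-chromen-2-yl]-2-methylpent-2-en-1-yl}-3-(4-methylpent-3-en-1-yl)furan-2(5H)-one | CC(C)=CCCC1=C[C@@H](C/C(C)=C/CC[C@@]2(C)C=Cc3cc(O)cc(C)c3O2)OC1=O | target

Total step count: 21. Longest linear sequence: 14 steps (steps 1 to 12, then 20 and 21); the butenolide branch (steps 13 to 19) has 7 steps before the union.

Steps most likely to fail

Step 9 (gold hydroarylation). What may go wrong is hydration of the gold-activated alkyne by adventitious water, ionisation of the tertiary propargylic C–O bond by the Lewis-acidic catalyst (erosion of enantiomeric purity or elimination), or acid-promoted oligomerisation of the chromene as it forms. The fallback sets out from 14 and activates the alkyne with an iodonium source instead of gold (I2, NaHCO3, MeCN, rt). This electrophilic carbocyclisation of aryl propargyl ethers is known and should give (2S)-6-(tert-butyldimethylsilyloxy)-2-[3-(tert-butyldimethylsilyloxy)propyl]-3-iodo-2,8-dimethyl-2H-chromene F1 by the same 6-endo attack, without a Lewis acid able to ionise the ether. Hydrodeiodination with Bu3SnH and catalytic Pd(PPh3)4 (zerovalent palladium) in THF at rt should then return the route to 15.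

Step 20 (nickel-catalysed decarboxylative alkenylation). What may go wrong is premature reduction of the redox-active ester to the alkane, reductive dimerisation of the alkenyl iodide, or trapping of the alkyl radical by the butenolide or the chromene double bond before nickel captures it. The fallback sets out from 19 and separates radical generation from C–C bond formation. Photochemical iododecarboxylation (LiI, catalytic PPh3, acetone, blue light) should give tert-butyl{[(2S)-2-(2-iodoethyl)-2,8-dimethyl-2H-chromen-6-yl]oxy}dimethylsilane F2. Insertion of activated Zn dust in the presence of LiCl (THF, rt) should convert it into {2-[(2S)-6-(tert-butyldimethylsilyloxy)-2,8-dimethyl-2H-chromen-2-yl]ethyl}zinc iodide F3. A Negishi coupling of F3 with 33 ([1,1'-bis(diphenylphosphino)ferrocene]PdCl2, THF, rt to 40 °C) should re-enter the route at 34.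

Step 4 (aryl ether formation). What may go wrong is slow substitution at the carbon flanked by the methyl group, which would let loss of acetylene from the tertiary alkoxide or base-induced degradation of the enyne compete. The fallback sets out from 5, whose sodium alkoxide (NaH, THF/toluene, 0 °C) would be arylated at rt with (4-cyano-2-methylphenyl)(2,4,6-trimethoxyphenyl)iodonium 4-methylbenzenesulfonate F4. This salt is made in one pot from commercial 4-iodo-3-methylbenzonitrile (mCPBA, TsOH·H2O, then 1,3,5-trimethoxybenzene, MeCN). Ligand coupling at the trivalent iodine transfers the electron-poor, ortho-substituted aryl group to oxygen; this metal-free O-arylation is known for alkoxides, tertiary ones included, and returns the route to 7.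

Further compounds
F1 | step 9 | (2S)-6-(tert-butyldimethylsilyloxy)-2-[3-(tert-butyldimethylsilyloxy)propyl]-3-iodo-2,8-dimethyl-2H-chromene | CC(C)(C)[Si](C)(C)OCCC[C@@]1(C)C(I)=Cc2cc(O[Si](C)(C)C(C)(C)C)cc(C)c2O1
F2 | step 20 | tert-butyl{[(2S)-2-(2-iodoethyl)-2,8-dimethyl-2H-chromen-6-yl]oxy}dimethylsilane | ICC[C@@]1(C)C=Cc2cc(O[Si](C)(C)C(C)(C)C)cc(C)c2O1
F3 | step 20 | {2-[(2S)-6-(tert-butyldimethylsilyloxy)-2,8-dimethyl-2H-chromen-2-yl]ethyl}zinc iodide | I[Zn]CC[C@@]1(C)C=Cc2cc(O[Si](C)(C)C(C)(C)C)cc(C)c2O1
F4 | step 4 | (4-cyano-2-methylphenyl)(2,4,6-trimethoxyphenyl)iodonium 4-methylbenzenesulfonate | COc1cc(OC)c([I+]c2ccc(C#N)cc2C)c(OC)c1.Cc1ccc(cc1)S([O-])(=O)=O
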